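**Retrosynthetic overview**

- Numbering: ring A = C1–C2–C3–C4(Me2)–C5–C10(Me); ring B = C5–C6(OAc)–C7(OH)–C8(Me, OH)–C9–C10; side chain C11=C12–C13(=O)–C14 on C9.
- Feature the strategy rests on: ring B, with its C5 stereocentre, an oxygen at C9 and a methyl-bearing C7=C8 alkene, is (R)-carvone. The gem-dimethyl carbon C4 is carvone's isopropenyl carbon plus one hydrogen atom, so ring A can be closed by a radical C3–C4 bond.
- Disconnections, from the target backwards: C11=C12 (Wittig); C6–O and C8–O (oxidation of the enolate and the silyl enol ether of a C7 ketone); C9–C11 (alkoxymethyllithium addition, then 1,3-oxidative transposition of oxygen from C9 to C7); C3–C4 (hydrogen-atom-transfer radical cyclization onto a vinyl sulfone); C10–C1 and C10–CH3 (two enolate alkylations of carvone).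
- Ring order: ring B comes from carvone; ring A is closed in step 5; no other ring is formed.

Key step: step 5

Remark on the chemistry: α/β refer to the usual drawing with the C10 methyl β. The epimers drawn at C2 (sulfone) and at the C9 carbinol are the expected major ones; both centres are erased later, so either epimer serves.

**Route**

Step 1
Reactants: 1 phenyl vinyl sulfone; 2 formaldehyde
Product: 3 2-(phenylsulfonyl)prop-2-en-1-ol
Conditions: 37% aq. CH2O, DABCO (0.5 equiv), THF, rt
Reagents that add atoms: formaldehyde (2), C=O
Why: Morita–Baylis–Hillman hydroxymethylation: DABCO adds to the vinyl sulfone, the α-sulfonyl carbanion adds to formaldehyde, and loss of DABCO restores the alkene; no stereocentre is formed.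

Step 2
Reactants: 3 2-(phenylsulfonyl)prop-2-en-1-ol
Product: 4 3-bromo-2-(phenylsulfonyl)prop-1-ene
Conditions: PBr3, Et2O, 0 °C
Reagents that add atoms: phosphorus tribromide, BrP(Br)Br
Why: Conversion of a primary allylic alcohol into the bromide through its phosphite ester; SN2 and SN2′ displacement give the same compound because the allyl unit is symmetrical.

Step 3
Reactants: 5 (R)-(−)-carvone; 6 iodomethane
Product: 8 (5R)-2,6-dimethyl-5-(prop-1-en-2-yl)cyclohex-2-en-1-one (6-methylcarvone; both epimers at the new centre), via lithium enolate of carvone 7 (not isolated)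
Conditions: LiN(i-Pr)2, THF, −78 °C; MeI, −78 → 0 °C
Reagents that add atoms: iodomethane (6), CI
Why: Kinetic α′-deprotonation of the cross-conjugated enone and SN2 methylation (enolate alkylation) put the future C10 methyl in place; the epimer mixture is of no consequence because this carbon is planarized again in step 4.

Step 4
Reactants: 8 6-methylcarvone; 4 3-bromo-2-(phenylsulfonyl)prop-1-ene
Product: 10 2,6-dimethyl-6-[2-(phenylsulfonyl)prop-2-en-1-yl]-5-(prop-1-en-2-yl)cyclohex-2-en-1-one with the 6-methyl cis and the sulfonylallyl arm trans to the isopropenyl group, via lithium enolate of 6-methylcarvone 9 (not isolated)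
Conditions: LiN(i-Pr)2, THF, −78 → −20 °C; then 4 (1.2 equiv), THF, −78 °C
Reagents that add atoms: 3-bromo-2-(phenylsulfonyl)prop-1-ene (4), BrCC(=C)S(=O)(=O)c1ccccc1
Why: Enolate alkylation (addition–elimination on the activated allylic bromide, same product as direct SN2); the electrophile should enter the tetrasubstituted enolate on the face anti to the C5 isopropenyl group, which sets quaternary C10 with the arm trans and the methyl cis to isopropenyl.

Step 5
Reactants: 10 the doubly alkylated carvone
Product: 11 trans-fused 2,5,5,8a-tetramethyl-7-(phenylsulfonyl)-4a,5,6,7,8,8a-hexahydronaphthalen-1(4H)-one (C9 ketone, C7=C8, 5α-H, 10β-CH3, PhSO2 on C2, equatorial epimer drawn)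
Conditions: Fe(acac)3 (0.5 equiv), PhSiH3 (2.5 equiv), EtOH/HOCH2CH2OH 5:1, 0.02 M, 60 °C
Reagents that add atoms: none
Why: The iron hydride formed from Fe(acac)3 and PhSiH3 in EtOH transfers a hydrogen atom to the CH2 terminus of the isopropenyl group, and the resulting tertiary C4 radical, now carrying both methyls, adds to the unsubstituted CH2 terminus (C3) of the vinyl sulfone; the α-sulfonyl C2 radical is then reduced by divalent iron and protonated by EtOH. The closest known reaction type is the Fe(acac)3/PhSiH3 reductive olefin coupling (hydrogen-atom-transfer Giese addition) in its intramolecular form. Ring A closes 6-endo-trig through the C3–C4 bond, and it can only be trans-fused because C5 (from carvone) and C10 (from step 4) already hold the two arms trans. The one new stereocentre, C2, is set in the final protonation and should favour the equatorial sulfone; it is erased in step 7. The step needs hydrogen-atom transfer to the isopropenyl group and not to the enone or the vinyl sulfone, which the higher electron density of the 1,1-dialkyl alkene secures. It also needs 6-endo and not 5-exo attack, which the sulfone secures by polarizing the acceptor toward its terminal carbon and because the 5-exo mode would join two fully substituted carbons.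

Step 6
Reactants: 11 the bicyclic sulfonyl enone; 12 tributyl[(methoxymethoxy)methyl]stannane
Product: 13 C9 tertiary allylic alcohol: 9-hydroxy-9-[(methoxymethoxy)methyl] adduct of 11 (C7=C8 and the C2 sulfone retained; 9β-OH drawn)
Conditions: 12 (3 equiv), n-BuLi (3 equiv), THF, −78 °C; then 11, −78 °C; AcOH quench
Reagents that add atoms: tributyl[(methoxymethoxy)methyl]stannane (12), CCCC[Sn](CCCC)(CCCC)COCOC
Why: Tin–lithium exchange gives (methoxymethoxy)methyllithium, which adds 1,2 to the C9 carbonyl anti to the axial C10 methyl and brings in C11; the excess covers reagent lost to harmless deprotonation α to the sulfone, and the carbinol configuration is lost in step 8.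

Step 7
Reactants: 13 the sulfonyl tertiary allylic alcohol
Product: 14 desulfonylated tertiary allylic alcohol (C2 = CH2; 9-hydroxy-9-[(methoxymethoxy)methyl], C7=C8)
Conditions: Mg turnings (I2-activated), MeOH, 50 °C
Reagents that add atoms: none
Why: Reductive desulfonylation by electron transfer from magnesium in methanol (C–S cleavage of the sulfone radical anion, further reduction, protonation); it is placed here because no enone or ketone is present to compete, and it removes the C2 stereocentre.

Step 8
Reactants: 14 the tertiary allylic alcohol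
Product: 15 transposed enone: C7 ketone, C8=C9, C9 bearing CH2OCH2OCH3 (C11)
Conditions: pyridinium chlorochromate [C5H5NH][CrO3Cl] (2 equiv), Celite, CH2Cl2, rt
Reagents that add atoms: pyridinium chlorochromate, [O-][Cr](=O)(=O)Cl.c1cc[nH+]cc1
Why: Babler–Dauben oxidative transposition: the tertiary allylic chromate ester undergoes a [3,3] shift that delivers a chromate oxygen to C7 and is then oxidized, which moves the oxygen function from C9 to C7 and places the alkene at C8=C9.

Step 9
Reactants: 15 the C7 enone
Product: 16 saturated C7 ketone with 9α-H (C11 β, equatorial) and 8β-CH3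
Conditions: H2 (10 bar), 10% Pd/C, EtOAc, rt
Reagents that add atoms: none
Why: Heterogeneous syn hydrogenation from the α face, opposite the axial C10 methyl, should set C9 with its hydrogen α and C11 β; C8 is planarized again in step 10 and the methoxymethyl ether is not hydrogenolysed.

Step 10
Reactants: 16 the saturated C7 ketone
Product: 17 C7 trimethylsilyl enol ether with the C7=C8 double bond
Conditions: Me3SiOTf, Et3N, CH2Cl2, 0 °C → rt
Reagents that add atoms: trimethylsilyl trifluoromethanesulfonate, C[Si](C)(C)OS(=O)(=O)C(F)(F)F
Why: Soft enolization under equilibrating silyl triflate/amine conditions should favour the more substituted C7=C8 silyl enol ether; with excess amine at this temperature the methoxymethyl acetal is left alone.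

Step 11
Reactants: 17 the silyl enol ether
Product: 20 8α-hydroxy-8β-methyl C7 ketone, via 7α,8α-epoxy silyl ether 18 (not isolated), via 8α-silyloxy ketone 19 (not isolated)
Conditions: m-CPBA, NaHCO3, CH2Cl2, −20 → 0 °C; then 1 M HCl, THF, 0 °C
Reagents that add atoms: 3-chloroperoxybenzoic acid, OOC(=O)c1cccc(Cl)c1
Why: Rubottom oxidation: epoxidation on the α face (the β face is screened by the syn-axial C10 methyl), ring opening with 1,4-silyl shift and desilylation should give the tertiary 8α-alcohol with the methyl β.

Step 12
Reactants: 20 the 8α-hydroxy ketone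
Product: 22 6α,8α-dihydroxy C7 ketone, via dipotassium enolate alkoxide 21 (not isolated)
Conditions: KN(SiMe3)2 (2.5 equiv), THF, −78 °C; 2-(phenylsulfonyl)-3-phenyloxaziridine, −78 °C; AcOH quench
Reagents that add atoms: 2-(phenylsulfonyl)-3-phenyloxaziridine, O=S(=O)(c1ccccc1)N1OC1c1ccccc1
Why: Davis enolate hydroxylation; C6 is the only enolizable position, and the oxaziridine should approach from the α face, away from the axial methyls on C4 and C10, to give the equatorial 6α-alcohol, which is also the more stable epimer.

Step 13
Reactants: 22 the 6α,8α-dihydroxy ketone; 23 acetic anhydride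
Product: 24 6α-acetoxy-8α-hydroxy C7 ketone
Conditions: Ac2O, pyridine, DMAP (cat.), CH2Cl2, 0 °C → rt
Reagents that add atoms: acetic anhydride (23), CC(=O)OC(C)=O
Why: DMAP-catalysed acylation of the secondary C6 hydroxyl; the tertiary C8 hydroxyl is too hindered to react under these conditions.

Step 14
Reactants: 24 the 6α-acetoxy ketone
Product: 25 6α-acetoxy-7β,8α-diol with C11 as its methoxymethyl ether
Conditions: NaBH4, CeCl3·7H2O, MeOH, −40 °C
Reagents that add atoms: none
Why: Hydride reduction by axial attack from the open α face (the β face is flanked by the axial C8 methyl) should give the equatorial 7β-alcohol; the low temperature and CeCl3 keep the medium from becoming basic enough for acetyl migration.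

Step 15
Reactants: 25 the methoxymethyl ether
Product: 26 6α-acetoxy-7β,8α,11-triol
Conditions: ZnBr2, n-PrSH, CH2Cl2, 0 °C
Reagents that add atoms: none
Why: Lewis acid/thiol cleavage of the methoxymethyl acetal; the thiol traps the methoxymethyl cation so that no methylene acetal forms with the C8 hydroxyl, and the acetate is untouched.

Step 16
Reactants: 26 the triol monoacetate
Product: 27 C11 aldehyde (6α-acetoxy-7β,8α-dihydroxy)
Conditions: TEMPO (cat.), PhI(OAc)2, CH2Cl2, rt
Reagents that add atoms: none
Why: Oxoammonium (TEMPO) oxidation is selective for the primary alcohol over the hindered secondary C7 and tertiary C8 hydroxyls and stops at the aldehyde.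

Step 17
Reactants: 27 the C11 aldehyde; 28 1-(triphenyl-λ5-phosphanylidene)propan-2-one
Product: 29 the target, (E)-enone with 6α-OAc, 7β-OH, 8α-OH, 8β-CH3 and 9β side chain
Conditions: 28 (2 equiv), toluene, 80 °C
Reagents that add atoms: 1-(triphenyl-λ5-phosphanylidene)propan-2-one (28), CC(=O)C=P(c1ccccc1)(c1ccccc1)c1ccccc1
Why: Wittig reaction with a stabilized acyl ylide should give the (E)-enone under neutral conditions that spare the β-hydroxy aldehyde and the acetate; C9 keeps its equatorial β substituent.

**Compound list**

1 | phenyl vinyl sulfone | C=CS(=O)(=O)c1ccccc1 | starting material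
2 | formaldehyde (37% aqueous) | C=O | starting material
3 | 2-(phenylsulfonyl)prop-2-en-1-ol | OCC(=C)S(=O)(=O)c1ccccc1 | intermediate
4 | 3-bromo-2-(phenylsulfonyl)prop-1-ene | BrCC(=C)S(=O)(=O)c1ccccc1 | intermediate
5 | (R)-(−)-carvone | O=C1C(C)=CC[C@@H](C(C)=C)C1 | starting material
6 | iodomethane | CI | starting material
7 | lithium α′-enolate of carvone | [Li]OC1=C[C@H](C(C)=C)CC=C1C | intermediate
8 | 6-methylcarvone (both epimers at the new centre) | O=C1C(C)=CC[C@@H](C(C)=C)C1C | intermediate
9 | lithium enolate of 6-methylcarvone | [Li]OC1=C(C)[C@H](C(C)=C)CC=C1C | intermediate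
10 | 2,6-dimethyl-6-[2-(phenylsulfonyl)prop-2-en-1-yl]-5-(prop-1-en-2-yl)cyclohex-2-en-1-one, arm trans to isopropenyl | O=C1C(C)=CC[C@@H](C(C)=C)[C@]1(C)CC(=C)S(=O)(=O)c1ccccc1 | intermediate
11 | trans-fused bicyclic enone, C9 ketone, C7=C8, PhSO2 on C2 | O=C1C(C)=CC[C@H]2C(C)(C)C[C@H](S(=O)(=O)c3ccccc3)C[C@@]21C | intermediate
12 | tributyl[(methoxymethoxy)methyl]stannane | CCCC[Sn](CCCC)(CCCC)COCOC | starting material
13 | C9 tertiary allylic alcohol with CH2OCH2OCH3 on C9 and PhSO2 on C2 | O[C@@]1(COCOC)C(C)=CC[C@H]2C(C)(C)C[C@H](S(=O)(=O)c3ccccc3)C[C@@]21C | intermediate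
14 | desulfonylated C9 tertiary allylic alcohol | O[C@@]1(COCOC)C(C)=CC[C@H]2C(C)(C)CCC[C@@]21C | intermediate
15 | C7 enone with C8=C9 and C11 methoxymethyl ether | O=C1C[C@H]2C(C)(C)CCC[C@]2(C)C(COCOC)=C1C | intermediate
16 | saturated C7 ketone, 9α-H, 8β-CH3 | O=C1C[C@H]2C(C)(C)CCC[C@]2(C)[C@@H](COCOC)[C@H]1C | intermediate
17 | C7 trimethylsilyl enol ether (C7=C8) | C[Si](C)(C)OC1=C(C)[C@H](COCOC)[C@@]2(C)CCCC(C)(C)[C@@H]2C1 | intermediate
18 | 7α,8α-epoxy 7-trimethylsilyl ether | C[Si](C)(C)O[C@]12O[C@@]1(C)[C@H](COCOC)[C@@]3(C)CCCC(C)(C)[C@@H]3C2 | intermediate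
19 | 8α-(trimethylsilyloxy) C7 ketone | O=C1C[C@H]2C(C)(C)CCC[C@]2(C)[C@@H](COCOC)[C@]1(C)O[Si](C)(C)C | intermediate
20 | 8α-hydroxy-8β-methyl C7 ketone | O=C1C[C@H]2C(C)(C)CCC[C@]2(C)[C@@H](COCOC)[C@]1(C)O | intermediate
21 | dipotassium C6=C7 enolate and C8 alkoxide of 20 | [K]OC1=C[C@H]2C(C)(C)CCC[C@]2(C)[C@@H](COCOC)[C@]1(C)O[K] | intermediate
22 | 6α,8α-dihydroxy C7 ketone | O=C1[C@H](O)[C@H]2C(C)(C)CCC[C@]2(C)[C@@H](COCOC)[C@]1(C)O | intermediate
23 | acetic anhydride | CC(=O)OC(C)=O | starting material
24 | 6α-acetoxy-8α-hydroxy C7 ketone | O=C1[C@H](OC(C)=O)[C@H]2C(C)(C)CCC[C@]2(C)[C@@H](COCOC)[C@]1(C)O | intermediate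
25 | 6α-acetoxy-7β,8α-diol, C11 methoxymethyl ether | O[C@H]1[C@H](OC(C)=O)[C@H]2C(C)(C)CCC[C@]2(C)[C@@H](COCOC)[C@]1(C)O | intermediate
26 | 6α-acetoxy-7β,8α,11-triol | O[C@H]1[C@H](OC(C)=O)[C@H]2C(C)(C)CCC[C@]2(C)[C@@H](CO)[C@]1(C)O | intermediate
27 | C11 aldehyde, 6α-acetoxy-7β,8α-dihydroxy | O[C@H]1[C@H](OC(C)=O)[C@H]2C(C)(C)CCC[C@]2(C)[C@@H](C=O)[C@]1(C)O | intermediate
28 | 1-(triphenyl-λ5-phosphanylidene)propan-2-one | CC(=O)C=P(c1ccccc1)(c1ccccc1)c1ccccc1 | starting material
29 | CNP0136046.1 | CC(=O)/C=C/[C@H]1[C@](C)(O)[C@@H](O)[C@H](OC(C)=O)[C@H]2C(C)(C)CCC[C@@]21C | target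

**Step count and risks**

Total step count: 17. Longest linear sequence: 16 steps (steps 1, 2 and 4–17, from phenyl vinyl sulfone through bromide 4 to the target). The branch from (R)-carvone (steps 3–17) is 15 steps long and joins this sequence in step 4.

Steps most likely to fail:

1. Step 5 (radical ring closure). The tertiary radical may be reduced to the isopropyl group before it cyclizes, the hydride may transfer hydrogen to the vinyl sulfone or the enone, or intermolecular addition may compete. Fallback: starting from 10, Markovnikov addition of HBr (HBr in AcOH, 0 °C) to the isopropenyl group should give the tertiary bromide F1. Slow addition of Bu3SnH with AIBN in benzene at 80 °C then generates the same C4 radical without any metal hydride and should close ring A onto the vinyl sulfone, returning to the route at 11.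

2. Step 9 (hydrogenation of the tetrasubstituted enone). Hydrogen uptake at the hindered C8=C9 bond may be too slow, or the allylic C11–O bond may be hydrogenolysed. Fallback: starting from 15, treatment with Mn(dpm)3 (dpm = dipivaloylmethanato; catalytic), PhSiH3 and O2 in i-PrOH should transfer a hydrogen atom to C9 and trap the C8 radical with oxygen as the 8α-hydroperoxy ketone F2. Reduction with P(OEt)3 returns to the route at 20. This bypasses steps 9–11 and also removes the regiochemical question of the enolization in step 10.

3. Step 17 (Wittig olefination). Addition of the stabilized ylide to the neopentyl-type aldehyde may be slow enough for retro-aldol cleavage or β-elimination of the C8 hydroxyl to take over on heating. Fallback: starting from 27, Takai iodo-olefination (CrCl2, CHI3, THF, 0 °C → rt) should give the (E)-vinyl iodide F3. Stille coupling with tributyl(1-ethoxyvinyl)stannane (Pd(PPh3)4, toluene, 80 °C) should then give the 2-ethoxy diene F4, and hydrolysis with dilute aqueous HCl in THF returns to the route at 29.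

**Further compounds**

F1 | step 5 | tertiary bromide from HBr addition to the isopropenyl group of 10 | O=C1C(C)=CC[C@@H](C(C)(C)Br)[C@]1(C)CC(=C)S(=O)(=O)c1ccccc1
F2 | step 9 | 8α-hydroperoxy-8β-methyl C7 ketone with C11 methoxymethyl ether | O=C1C[C@H]2C(C)(C)CCC[C@]2(C)[C@@H](COCOC)[C@]1(C)OO
F3 | step 17 | (E)-vinyl iodide at C11=C12 | O[C@H]1[C@H](OC(C)=O)[C@H]2C(C)(C)CCC[C@]2(C)[C@@H](/C=C/I)[C@]1(C)O
F4 | step 17 | (E)-2-ethoxy-1,3-diene (enol ether of the target ketone) | O[C@H]1[C@H](OC(C)=O)[C@H]2C(C)(C)CCC[C@]2(C)[C@@H](/C=C/C(=C)OCC)[C@]1(C)O
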